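**Plan**
Cuts, after removal of seven O‑benzyl groups: in unit 2 (the naringenin‑type chromanone bound through C8) the C2–aryl bond, then O1–C2/C2–C3 and C4–C4a of its pyranone ring; in unit 1 (the catechol‑bearing chromanone) C3–C4, then O1–C8a, then the C3–C8 bond between the two units.
Enabling feature: C3 and C4 of ring C of unit 1 lie between ring A and the di‑ortho‑oxygenated aryl ring of unit 2; at the 2H‑chromene oxidation level the C3=C4 bond carries no stereocentre and is what a ring‑closing metathesis of a 2‑vinylphenyl 2‑arylallyl ether delivers.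
Forward order: ketone α‑arylation joins the unit 2 ring to the future C3, α‑methylenation and carbonyl reduction give the allylic alcohol, SNAr attaches ring A, methylenation and metathesis close ring C; hydroboration/oxidation gives the unit 1 chromanone; the pyranone ring of unit 2 is built last (acetyl, chromone, conjugate arylation), then hydrogenolysis.
Stereochemistry: C2 of unit 1 from the oxazaborolidine (CBS) reduction, kept through the SNAr etherification; C3 of unit 1 from hydroboration anti to the C2 aryl group (aryl groups cis); C2 of unit 2 from a ligand‑controlled palladium‑catalysed conjugate addition.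

Key step: step 11

Remarks on the chemistry (assumptions):
- In step 6 the twisted 1‑arylvinyl group is taken as the larger carbonyl substituent; the oxazaborolidine is defined as the enantiomer that gives the (S)‑carbinol.
- In step 19 the (R)‑pyridine–oxazoline ligand is written because the (S)‑ligand is known to give (R)‑flavanones from chromones.
- From step 13 on, C3 of unit 1 is α to a ketone; strong base is avoided in every later step so that the cis arrangement from step 12 is kept. Rotamers about the C3–aryl bond are treated as one compound.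

Step 1
Reactants: 1 phloroglucinol
Product: 2 3,5-bis(methoxymethoxy)phenol
Conditions: MOMCl (2 equiv), i-Pr2NEt, DMF, 0 °C → rt
Reagents that add atoms: chloromethyl methyl ether, COCCl
Why: Statistical O‑alkylation (Williamson type) of the symmetrical triol with two equivalents of the chloromethyl ether should give mainly the bis‑ether, which is separated from mono‑ and tris‑ether by chromatography.

Step 2
Reactants: 2 3,5-bis(methoxymethoxy)phenol
Product: 3 1-(benzyloxy)-3,5-bis(methoxymethoxy)benzene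
Conditions: BnBr, K2CO3, DMF, rt
Reagents that add atoms: benzyl bromide, BrCc1ccccc1
Why: Williamson ether synthesis on the one remaining phenol.

Step 3
Reactants: 3 1-(benzyloxy)-3,5-bis(methoxymethoxy)benzene
Product: 5 5-(benzyloxy)-2-bromo-1,3-bis(methoxymethoxy)benzene, via aryllithium 4 (not isolated)
Conditions: n-BuLi, THF, 0 °C; then BrCH2CH2Br, −78 °C → rt
Reagents that add atoms: 1,2-dibromoethane, BrCCBr
Why: Directed ortho‑metalation should occur at the carbon flanked by the two chelating methoxymethoxy groups rather than next to the benzyloxy group, and the aryllithium is brominated by bromine transfer from 1,2‑dibromoethane.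

Step 4
Reactants: 5 5-(benzyloxy)-2-bromo-1,3-bis(methoxymethoxy)benzene; 6 1-[3,4-bis(benzyloxy)phenyl]ethan-1-one
Product: 7 2-[4-(benzyloxy)-2,6-bis(methoxymethoxy)phenyl]-1-[3,4-bis(benzyloxy)phenyl]ethan-1-one
Conditions: Pd2(dba)3 (2.5 mol %), 2-dicyclohexylphosphino-2′,4′,6′-triisopropylbiphenyl (XPhos), NaOt-Bu, toluene, 80 °C
Reagents that add atoms: none
Why: Palladium‑catalysed α‑arylation of a methyl ketone enolate (oxidative addition of the aryl bromide to zerovalent palladium, enolate transfer, reductive elimination), in which the bulky biarylphosphine accepts the di‑ortho‑substituted bromide and the crowded product resists a second arylation.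

Step 5
Reactants: 7 2-[4-(benzyloxy)-2,6-bis(methoxymethoxy)phenyl]-1-[3,4-bis(benzyloxy)phenyl]ethan-1-one
Product: 9 2-[4-(benzyloxy)-2,6-bis(methoxymethoxy)phenyl]-1-[3,4-bis(benzyloxy)phenyl]prop-2-en-1-one, via Mannich base 8 (not isolated)
Conditions: CH2(NMe2)2, Ac2O, THF, 0 → 50 °C
Reagents that add atoms: bis(dimethylamino)methane, CN(C)CN(C)C
Why: Mannich reaction of the ketone with the iminium ion formed from the aminal and acetic anhydride, followed by β‑elimination of dimethylamine, is the standard α‑methylenation of deoxybenzoins.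

Step 6
Reactants: 9 2-[4-(benzyloxy)-2,6-bis(methoxymethoxy)phenyl]-1-[3,4-bis(benzyloxy)phenyl]prop-2-en-1-one
Product: 11 (1S)-2-[4-(benzyloxy)-2,6-bis(methoxymethoxy)phenyl]-1-[3,4-bis(benzyloxy)phenyl]prop-2-en-1-ol, via catechol borate 10 (not isolated)
Conditions: 1-methyl-3,3-diphenyltetrahydro-1H,3H-pyrrolo[1,2-c][1,3,2]oxazaborole (20 mol %, enantiomer giving the (1S) product), catecholborane, toluene, −78 °C; then H2O
Reagents that add atoms: none
Why: Corey–Bakshi–Shibata reduction, in which the ketone binds the oxazaborolidine anti to the bulkier 1‑arylvinyl group and hydride is delivered 1,2 to one carbonyl face, should give the (S)‑carbinol with the appropriate catalyst enantiomer while the mild borane at low temperature leaves the 1,1‑disubstituted alkene alone.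

Step 7
Reactants: 12 5-fluororesorcinol
Product: 13 1,3-bis(benzyloxy)-5-fluorobenzene
Conditions: BnBr, K2CO3, DMF, 60 °C
Reagents that add atoms: benzyl bromide, BrCc1ccccc1
Why: Twofold Williamson ether synthesis.

Step 8
Reactants: 13 1,3-bis(benzyloxy)-5-fluorobenzene
Product: 15 2,4-bis(benzyloxy)-6-fluorobenzaldehyde, via iminium chloride 14 (not isolated)
Conditions: POCl3, DMF, 0 → 60 °C; then H2O
Reagents that add atoms: N,N-dimethylformamide, CN(C)C=O; water, O
Why: Vilsmeier–Haack formylation should take place para to one benzyloxy group and ortho to the other, next to fluorine, because the position between the two benzyloxy groups is sterically shielded.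

Step 9
Reactants: 11 (1S)-2-[4-(benzyloxy)-2,6-bis(methoxymethoxy)phenyl]-1-[3,4-bis(benzyloxy)phenyl]prop-2-en-1-ol; 15 2,4-bis(benzyloxy)-6-fluorobenzaldehyde
Product: 16 2,4-bis(benzyloxy)-6-{[(1S)-2-[4-(benzyloxy)-2,6-bis(methoxymethoxy)phenyl]-1-[3,4-bis(benzyloxy)phenyl]prop-2-en-1-yl]oxy}benzaldehyde
Conditions: NaH, DMF, 0 °C → rt
Reagents that add atoms: none
Why: Nucleophilic aromatic substitution (addition–elimination) of the fluoride ortho to the formyl group by the sodium alkoxide leaves the carbinol C–O bond intact, so the configuration of 11 is retained.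

Step 10
Reactants: 16 2,4-bis(benzyloxy)-6-{[(1S)-2-[4-(benzyloxy)-2,6-bis(methoxymethoxy)phenyl]-1-[3,4-bis(benzyloxy)phenyl]prop-2-en-1-yl]oxy}benzaldehyde
Product: 17 1,5-bis(benzyloxy)-3-{[(1S)-2-[4-(benzyloxy)-2,6-bis(methoxymethoxy)phenyl]-1-[3,4-bis(benzyloxy)phenyl]prop-2-en-1-yl]oxy}-2-ethenylbenzene
Conditions: Ph3PCH3Br, KOt-Bu, THF, 0 °C → rt
Reagents that add atoms: methyltriphenylphosphonium bromide, C[P+](c1ccccc1)(c1ccccc1)c1ccccc1.[Br-]
Why: Wittig methylenation of the aryl aldehyde with the non‑stabilised ylide, which is not basic enough to deprotonate the allylic ether carbon.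

Step 11
Reactants: 17 1,5-bis(benzyloxy)-3-{[(1S)-2-[4-(benzyloxy)-2,6-bis(methoxymethoxy)phenyl]-1-[3,4-bis(benzyloxy)phenyl]prop-2-en-1-yl]oxy}-2-ethenylbenzene
Product: 18 (2S)-5,7-bis(benzyloxy)-3-[4-(benzyloxy)-2,6-bis(methoxymethoxy)phenyl]-2-[3,4-bis(benzyloxy)phenyl]-2H-chromene
Conditions: RuCl2(=CHPh)(H2IMes)(PCy3) (second-generation Grubbs catalyst, 10 mol %), toluene (0.005 M), 60 °C, Ar purge, dark
Reagents that add atoms: none
Why: The ruthenium benzylidene first exchanges with the styrene terminus by [2+2] cycloaddition and cycloreversion, the new aryl‑substituted carbene adds intramolecularly to the 1,1‑disubstituted alkene, and opening of the ruthenacyclobutane releases the chromene and a ruthenium methylidene, with ethene as the only by‑product. The closest known reaction type is the ring‑closing metathesis of 2‑vinylphenyl allyl ethers, 2‑arylallyl ethers included, to 2H‑chromenes with second‑generation ruthenium carbenes. Ring C closes as a six‑membered ring by formation of the C3=C4 double bond through this alkene metathesis, driven by loss of ethene. No stereocentre is formed, and C2 keeps its configuration because no bond to it is made or broken. The step needs ring closure to win over intermolecular metathesis, which high dilution, the six‑membered closure and the reluctance of both hindered alkenes to homodimerise should secure. It also needs the allylic ether centre to survive, which neutral conditions, moderate temperature and exclusion of light (no electrocyclic opening of the 2H‑chromene) should secure.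

Step 12
Reactants: 18 (2S)-5,7-bis(benzyloxy)-3-[4-(benzyloxy)-2,6-bis(methoxymethoxy)phenyl]-2-[3,4-bis(benzyloxy)phenyl]-2H-chromene
Product: 20 (2R,3S,4S)-5,7-bis(benzyloxy)-3-[4-(benzyloxy)-2,6-bis(methoxymethoxy)phenyl]-2-[3,4-bis(benzyloxy)phenyl]-3,4-dihydro-2H-chromen-4-ol, via C4 alkylborane 19 (not isolated)
Conditions: BH3·THF, THF, 0 °C → rt; then NaOH, H2O2, 0 °C
Reagents that add atoms: hydrogen peroxide, OO
Why: Hydroboration–oxidation, in which borane adds syn across C3=C4 from the face opposite the pseudo‑axial C2 aryl group with boron at the less substituted C4, should place the new C3–H trans to the C2 aryl group (aryl groups cis), and the C–B bond is oxidised with retention.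

Step 13
Reactants: 20 (2R,3S,4S)-5,7-bis(benzyloxy)-3-[4-(benzyloxy)-2,6-bis(methoxymethoxy)phenyl]-2-[3,4-bis(benzyloxy)phenyl]-3,4-dihydro-2H-chromen-4-ol
Product: 21 (2R,3R)-5,7-bis(benzyloxy)-3-[4-(benzyloxy)-2,6-bis(methoxymethoxy)phenyl]-2-[3,4-bis(benzyloxy)phenyl]-2,3-dihydro-4H-chromen-4-one
Conditions: Dess–Martin periodinane, NaHCO3, CH2Cl2, 0 °C → rt
Reagents that add atoms: none
Why: Dess–Martin oxidation of the secondary benzylic alcohol under buffered, non‑enolising conditions should leave the C3 configuration untouched.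

Step 14
Reactants: 21 (2R,3R)-5,7-bis(benzyloxy)-3-[4-(benzyloxy)-2,6-bis(methoxymethoxy)phenyl]-2-[3,4-bis(benzyloxy)phenyl]-2,3-dihydro-4H-chromen-4-one
Product: 22 (2R,3R)-5,7-bis(benzyloxy)-3-[4-(benzyloxy)-2,6-dihydroxyphenyl]-2-[3,4-bis(benzyloxy)phenyl]-2,3-dihydro-4H-chromen-4-one
Conditions: HCl (1.25 M in MeOH), THF, rt
Reagents that add atoms: none
Why: Acid‑catalysed acetal exchange with methanol removes both methoxymethyl ethers, and brief exposure to dilute acid at room temperature should spare the benzyl ethers and avoid cyclodehydration of the ortho‑hydroxyaryl ketone.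

Step 15
Reactants: 22 (2R,3R)-5,7-bis(benzyloxy)-3-[4-(benzyloxy)-2,6-dihydroxyphenyl]-2-[3,4-bis(benzyloxy)phenyl]-2,3-dihydro-4H-chromen-4-one
Product: 23 (2R,3R)-5,7-bis(benzyloxy)-3-[4-(benzyloxy)-2,6-dihydroxy-3-iodophenyl]-2-[3,4-bis(benzyloxy)phenyl]-2,3-dihydro-4H-chromen-4-one
Conditions: NIS (1.0 equiv), MeCN–CH2Cl2, −40 → 0 °C, dark
Reagents that add atoms: N-iodosuccinimide, O=C1CCC(=O)N1I
Why: Electrophilic aromatic iodination should go to the free resorcinol ring, by far the most nucleophilic arene, whose two open positions are equivalent, so one equivalent of reagent gives a single mono‑iodide.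

Step 16
Reactants: 23 (2R,3R)-5,7-bis(benzyloxy)-3-[4-(benzyloxy)-2,6-dihydroxy-3-iodophenyl]-2-[3,4-bis(benzyloxy)phenyl]-2,3-dihydro-4H-chromen-4-one
Product: 25 (2R,3R)-3-[3-acetyl-4-(benzyloxy)-2,6-dihydroxyphenyl]-5,7-bis(benzyloxy)-2-[3,4-bis(benzyloxy)phenyl]-2,3-dihydro-4H-chromen-4-one, via enol ether 24 (not isolated)
Conditions: Bu3Sn–C(OEt)=CH2, PdCl2(PPh3)2 (5 mol %), toluene, 90 °C; then 1 M HCl, THF, rt
Reagents that add atoms: tributyl(1-ethoxyvinyl)stannane, CCCC[Sn](CCCC)(CCCC)C(=C)OCC; water, O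
Why: Stille coupling with the 1‑ethoxyvinylstannane as an acetyl equivalent, followed by mild hydrolysis of the enol ether, installs the acetyl group without the Lewis acids of a Friedel–Crafts acylation, which would endanger the benzyl ethers and C3.

Step 17
Reactants: 25 (2R,3R)-3-[3-acetyl-4-(benzyloxy)-2,6-dihydroxyphenyl]-5,7-bis(benzyloxy)-2-[3,4-bis(benzyloxy)phenyl]-2,3-dihydro-4H-chromen-4-one
Product: 26 (2R,3R)-3-[3-acetyl-4,6-bis(benzyloxy)-2-hydroxyphenyl]-5,7-bis(benzyloxy)-2-[3,4-bis(benzyloxy)phenyl]-2,3-dihydro-4H-chromen-4-one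
Conditions: BnOH, PPh3, DIAD, THF, 0 °C → rt
Reagents that add atoms: benzyl alcohol, OCc1ccccc1
Why: Mitsunobu etherification under essentially neutral conditions should select the more acidic, non‑chelated phenol para to the acetyl group and leave the hydroxyl that is hydrogen‑bonded to the acetyl carbonyl free.

Step 18
Reactants: 26 (2R,3R)-3-[3-acetyl-4,6-bis(benzyloxy)-2-hydroxyphenyl]-5,7-bis(benzyloxy)-2-[3,4-bis(benzyloxy)phenyl]-2,3-dihydro-4H-chromen-4-one
Product: 28 (2R,3R)-5,7-bis(benzyloxy)-3-[5,7-bis(benzyloxy)-4-oxo-4H-chromen-8-yl]-2-[3,4-bis(benzyloxy)phenyl]-2,3-dihydro-4H-chromen-4-one, via enaminone 27 (not isolated)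
Conditions: Me2NCH(OMe)2, toluene, 80 °C; then 1 M HCl, CH2Cl2, rt
Reagents that add atoms: N,N-dimethylformamide dimethyl acetal, COC(OC)N(C)C
Why: Condensation of the methyl ketone with the amide acetal gives the enaminone, and acid‑promoted conjugate addition of the ortho hydroxyl with loss of dimethylamine closes the pyranone ring (enaminone route to chromones); the tertiary C3–H of unit 1 cannot condense.

Step 19
Reactants: 28 (2R,3R)-5,7-bis(benzyloxy)-3-[5,7-bis(benzyloxy)-4-oxo-4H-chromen-8-yl]-2-[3,4-bis(benzyloxy)phenyl]-2,3-dihydro-4H-chromen-4-one; 29 4-(benzyloxy)phenylboronic acid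
Product: 30 (2R,3R)-5,7-bis(benzyloxy)-3-{(2S)-5,7-bis(benzyloxy)-2-[4-(benzyloxy)phenyl]-4-oxo-3,4-dihydro-2H-chromen-8-yl}-2-[3,4-bis(benzyloxy)phenyl]-2,3-dihydro-4H-chromen-4-one
Conditions: Pd(OCOCF3)2 (10 mol %), (R)-4-tert-butyl-2-(pyridin-2-yl)-4,5-dihydro-1,3-oxazole (12 mol %), NH4PF6 (30 mol %), H2O, ClCH2CH2Cl, 60 °C
Reagents that add atoms: none
Why: Palladium‑catalysed asymmetric conjugate addition of an arylboronic acid to a chromone (aryl transfer to cationic divalent palladium, face‑selective carbopalladation, protonation of the palladium enolate), in which the chiral pyridine–oxazoline ligand and not the remote centres of unit 1 should set the (2S) centre of unit 2.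

Step 20
Reactants: 30 (2R,3R)-5,7-bis(benzyloxy)-3-{(2S)-5,7-bis(benzyloxy)-2-[4-(benzyloxy)phenyl]-4-oxo-3,4-dihydro-2H-chromen-8-yl}-2-[3,4-bis(benzyloxy)phenyl]-2,3-dihydro-4H-chromen-4-one
Product: 31 (2R,3R)-2-(3,4-dihydroxyphenyl)-5,7-dihydroxy-3-[(2S)-5,7-dihydroxy-2-(4-hydroxyphenyl)-4-oxo-3,4-dihydro-2H-chromen-8-yl]-2,3-dihydro-4H-chromen-4-one
Conditions: H2 (1 atm), 10% Pd/C (palladium on carbon), EtOAc–MeOH, rt
Reagents that add atoms: none
Why: Hydrogenolysis of the seven benzyl ethers over palladium under neutral conditions should neither enolise C3 nor reduce the hydrogen‑bonded aryl ketones.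

**Compound list**
1 | phloroglucinol (benzene-1,3,5-triol) | Oc1cc(O)cc(O)c1 | starting material
2 | 3,5-bis(methoxymethoxy)phenol | COCOc1cc(O)cc(OCOC)c1 | intermediate
3 | 1-(benzyloxy)-3,5-bis(methoxymethoxy)benzene | COCOc1cc(OCc2ccccc2)cc(OCOC)c1 | intermediate
4 | [4-(benzyloxy)-2,6-bis(methoxymethoxy)phenyl]lithium | [Li]c1c(OCOC)cc(OCc2ccccc2)cc1OCOC | intermediate
5 | 5-(benzyloxy)-2-bromo-1,3-bis(methoxymethoxy)benzene | Brc1c(OCOC)cc(OCc2ccccc2)cc1OCOC | intermediate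
6 | 1-[3,4-bis(benzyloxy)phenyl]ethan-1-one | CC(=O)c1ccc(OCc2ccccc2)c(OCc2ccccc2)c1 | starting material
7 | 2-[4-(benzyloxy)-2,6-bis(methoxymethoxy)phenyl]-1-[3,4-bis(benzyloxy)phenyl]ethan-1-one | COCOc1cc(OCc2ccccc2)cc(OCOC)c1CC(=O)c1ccc(OCc2ccccc2)c(OCc2ccccc2)c1 | intermediate
8 | racemic 2-[4-(benzyloxy)-2,6-bis(methoxymethoxy)phenyl]-1-[3,4-bis(benzyloxy)phenyl]-3-(dimethylamino)propan-1-one | COCOc1cc(OCc2ccccc2)cc(OCOC)c1C(CN(C)C)C(=O)c1ccc(OCc2ccccc2)c(OCc2ccccc2)c1 | intermediate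
9 | 2-[4-(benzyloxy)-2,6-bis(methoxymethoxy)phenyl]-1-[3,4-bis(benzyloxy)phenyl]prop-2-en-1-one | COCOc1cc(OCc2ccccc2)cc(OCOC)c1C(=C)C(=O)c1ccc(OCc2ccccc2)c(OCc2ccccc2)c1 | intermediate
10 | 2-{[(1S)-2-[4-(benzyloxy)-2,6-bis(methoxymethoxy)phenyl]-1-[3,4-bis(benzyloxy)phenyl]prop-2-en-1-yl]oxy}-1,3,2-benzodioxaborole | c1ccc2OB(O[C@@H](c3ccc(OCc4ccccc4)c(OCc4ccccc4)c3)C(=C)c3c(OCOC)cc(OCc4ccccc4)cc3OCOC)Oc2c1 | intermediate
11 | (1S)-2-[4-(benzyloxy)-2,6-bis(methoxymethoxy)phenyl]-1-[3,4-bis(benzyloxy)phenyl]prop-2-en-1-ol | O[C@@H](c1ccc(OCc2ccccc2)c(OCc2ccccc2)c1)C(=C)c1c(OCOC)cc(OCc2ccccc2)cc1OCOC | intermediate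
12 | 5-fluororesorcinol (5-fluorobenzene-1,3-diol) | Oc1cc(O)cc(F)c1 | starting material
13 | 1,3-bis(benzyloxy)-5-fluorobenzene | Fc1cc(OCc2ccccc2)cc(OCc2ccccc2)c1 | intermediate
14 | N-{[2,4-bis(benzyloxy)-6-fluorophenyl]methylidene}-N-methylmethanaminium chloride | C[N+](C)=Cc1c(F)cc(OCc2ccccc2)cc1OCc1ccccc1.[Cl-] | intermediate
15 | 2,4-bis(benzyloxy)-6-fluorobenzaldehyde | O=Cc1c(F)cc(OCc2ccccc2)cc1OCc1ccccc1 | intermediate
16 | 2,4-bis(benzyloxy)-6-{[(1S)-2-[4-(benzyloxy)-2,6-bis(methoxymethoxy)phenyl]-1-[3,4-bis(benzyloxy)phenyl]prop-2-en-1-yl]oxy}benzaldehyde | O=Cc1c(OCc2ccccc2)cc(OCc2ccccc2)cc1O[C@@H](c1ccc(OCc2ccccc2)c(OCc2ccccc2)c1)C(=C)c1c(OCOC)cc(OCc2ccccc2)cc1OCOC | intermediate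
17 | 1,5-bis(benzyloxy)-3-{[(1S)-2-[4-(benzyloxy)-2,6-bis(methoxymethoxy)phenyl]-1-[3,4-bis(benzyloxy)phenyl]prop-2-en-1-yl]oxy}-2-ethenylbenzene | C=Cc1c(OCc2ccccc2)cc(OCc2ccccc2)cc1O[C@@H](c1ccc(OCc2ccccc2)c(OCc2ccccc2)c1)C(=C)c1c(OCOC)cc(OCc2ccccc2)cc1OCOC | intermediate
18 | (2S)-5,7-bis(benzyloxy)-3-[4-(benzyloxy)-2,6-bis(methoxymethoxy)phenyl]-2-[3,4-bis(benzyloxy)phenyl]-2H-chromene | COCOc1cc(OCc2ccccc2)cc(OCOC)c1C1=Cc2c(OCc3ccccc3)cc(OCc3ccccc3)cc2O[C@H]1c1ccc(OCc2ccccc2)c(OCc2ccccc2)c1 | intermediate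
19 | [(2R,3R,4S)-5,7-bis(benzyloxy)-3-[4-(benzyloxy)-2,6-bis(methoxymethoxy)phenyl]-2-[3,4-bis(benzyloxy)phenyl]-3,4-dihydro-2H-chromen-4-yl]borane (boron and the new C3–H on the face opposite the C2 aryl group) | COCOc1cc(OCc2ccccc2)cc(OCOC)c1[C@H]1[C@H](B)c2c(OCc3ccccc3)cc(OCc3ccccc3)cc2O[C@H]1c1ccc(OCc2ccccc2)c(OCc2ccccc2)c1 | intermediate
20 | (2R,3S,4S)-5,7-bis(benzyloxy)-3-[4-(benzyloxy)-2,6-bis(methoxymethoxy)phenyl]-2-[3,4-bis(benzyloxy)phenyl]-3,4-dihydro-2H-chromen-4-ol (aryl groups cis, 4-OH trans to the C3 aryl group) | COCOc1cc(OCc2ccccc2)cc(OCOC)c1[C@H]1[C@H](O)c2c(OCc3ccccc3)cc(OCc3ccccc3)cc2O[C@H]1c1ccc(OCc2ccccc2)c(OCc2ccccc2)c1 | intermediate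
21 | (2R,3R)-5,7-bis(benzyloxy)-3-[4-(benzyloxy)-2,6-bis(methoxymethoxy)phenyl]-2-[3,4-bis(benzyloxy)phenyl]-2,3-dihydro-4H-chromen-4-one | COCOc1cc(OCc2ccccc2)cc(OCOC)c1[C@H]1C(=O)c2c(OCc3ccccc3)cc(OCc3ccccc3)cc2O[C@H]1c1ccc(OCc2ccccc2)c(OCc2ccccc2)c1 | intermediate
22 | (2R,3R)-5,7-bis(benzyloxy)-3-[4-(benzyloxy)-2,6-dihydroxyphenyl]-2-[3,4-bis(benzyloxy)phenyl]-2,3-dihydro-4H-chromen-4-one | Oc1cc(OCc2ccccc2)cc(O)c1[C@H]1C(=O)c2c(OCc3ccccc3)cc(OCc3ccccc3)cc2O[C@H]1c1ccc(OCc2ccccc2)c(OCc2ccccc2)c1 | intermediate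
23 | (2R,3R)-5,7-bis(benzyloxy)-3-[4-(benzyloxy)-2,6-dihydroxy-3-iodophenyl]-2-[3,4-bis(benzyloxy)phenyl]-2,3-dihydro-4H-chromen-4-one | Oc1cc(OCc2ccccc2)c(I)c(O)c1[C@H]1C(=O)c2c(OCc3ccccc3)cc(OCc3ccccc3)cc2O[C@H]1c1ccc(OCc2ccccc2)c(OCc2ccccc2)c1 | intermediate
24 | (2R,3R)-5,7-bis(benzyloxy)-3-[4-(benzyloxy)-3-(1-ethoxyethenyl)-2,6-dihydroxyphenyl]-2-[3,4-bis(benzyloxy)phenyl]-2,3-dihydro-4H-chromen-4-one | Oc1cc(OCc2ccccc2)c(C(=C)OCC)c(O)c1[C@H]1C(=O)c2c(OCc3ccccc3)cc(OCc3ccccc3)cc2O[C@H]1c1ccc(OCc2ccccc2)c(OCc2ccccc2)c1 | intermediate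
25 | (2R,3R)-3-[3-acetyl-4-(benzyloxy)-2,6-dihydroxyphenyl]-5,7-bis(benzyloxy)-2-[3,4-bis(benzyloxy)phenyl]-2,3-dihydro-4H-chromen-4-one | Oc1cc(OCc2ccccc2)c(C(C)=O)c(O)c1[C@H]1C(=O)c2c(OCc3ccccc3)cc(OCc3ccccc3)cc2O[C@H]1c1ccc(OCc2ccccc2)c(OCc2ccccc2)c1 | intermediate
26 | (2R,3R)-3-[3-acetyl-4,6-bis(benzyloxy)-2-hydroxyphenyl]-5,7-bis(benzyloxy)-2-[3,4-bis(benzyloxy)phenyl]-2,3-dihydro-4H-chromen-4-one | C(c1ccccc1)Oc1cc(OCc2ccccc2)c(C(C)=O)c(O)c1[C@H]1C(=O)c2c(OCc3ccccc3)cc(OCc3ccccc3)cc2O[C@H]1c1ccc(OCc2ccccc2)c(OCc2ccccc2)c1 | intermediate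
27 | (2R,3R)-5,7-bis(benzyloxy)-3-{4,6-bis(benzyloxy)-3-[(2E)-3-(dimethylamino)prop-2-enoyl]-2-hydroxyphenyl}-2-[3,4-bis(benzyloxy)phenyl]-2,3-dihydro-4H-chromen-4-one | C(c1ccccc1)Oc1cc(OCc2ccccc2)c(C(=O)/C=C/N(C)C)c(O)c1[C@H]1C(=O)c2c(OCc3ccccc3)cc(OCc3ccccc3)cc2O[C@H]1c1ccc(OCc2ccccc2)c(OCc2ccccc2)c1 | intermediate
28 | (2R,3R)-5,7-bis(benzyloxy)-3-[5,7-bis(benzyloxy)-4-oxo-4H-chromen-8-yl]-2-[3,4-bis(benzyloxy)phenyl]-2,3-dihydro-4H-chromen-4-one | O=c1ccoc2c1c(OCc1ccccc1)cc(OCc1ccccc1)c2[C@H]1C(=O)c2c(OCc3ccccc3)cc(OCc3ccccc3)cc2O[C@H]1c1ccc(OCc2ccccc2)c(OCc2ccccc2)c1 | intermediate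
29 | 4-(benzyloxy)phenylboronic acid | OB(O)c1ccc(OCc2ccccc2)cc1 | starting material
30 | (2R,3R)-5,7-bis(benzyloxy)-3-{(2S)-5,7-bis(benzyloxy)-2-[4-(benzyloxy)phenyl]-4-oxo-3,4-dihydro-2H-chromen-8-yl}-2-[3,4-bis(benzyloxy)phenyl]-2,3-dihydro-4H-chromen-4-one | O=C1C[C@@H](c2ccc(OCc3ccccc3)cc2)Oc2c1c(OCc1ccccc1)cc(OCc1ccccc1)c2[C@H]1C(=O)c2c(OCc3ccccc3)cc(OCc3ccccc3)cc2O[C@H]1c1ccc(OCc2ccccc2)c(OCc2ccccc2)c1 | intermediate
31 | (2R,3R)-2-(3,4-dihydroxyphenyl)-5,7-dihydroxy-3-[(2S)-5,7-dihydroxy-2-(4-hydroxyphenyl)-4-oxo-3,4-dihydro-2H-chromen-8-yl]-2,3-dihydro-4H-chromen-4-one | O=C1C[C@@H](c2ccc(O)cc2)Oc2c1c(O)cc(O)c2[C@H]1C(=O)c2c(O)cc(O)cc2O[C@H]1c1ccc(O)c(O)c1 | target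

**Step count and risks**
Total: 20 steps. Longest linear sequence: 18 steps (steps 1–6 and 9–20); the ring A aldehyde 15 takes 2 steps (7–8).

The three steps most likely to fail:

Step 11. Both alkenes are flanked by ortho substituents, so the carbene formed at the styrene may rest as an ortho‑alkoxy chelate and fail to engage the 1,1‑disubstituted alkene; ruthenium hydrides may also isomerise the allylic ether. The fallback sets out from aldehyde 16. Lemieux–Johnson cleavage of its 1,1‑disubstituted alkene (OsO4 cat., NaIO4, 2,6‑lutidine, dioxane–H2O) would give the keto aldehyde 2,4-bis(benzyloxy)-6-{(1S)-2-[4-(benzyloxy)-2,6-bis(methoxymethoxy)phenyl]-1-[3,4-bis(benzyloxy)phenyl]-2-oxoethoxy}benzaldehyde F1. Intramolecular McMurry coupling with low‑valent titanium (TiCl3, Zn(Cu), DME, reflux, slow addition) would then join the two carbonyl carbons as C3=C4 and come back to the route at chromene 18. The α‑aryloxy ketone is kept away from base, and the configurational purity at C2 would have to be checked after the coupling.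

Step 12. Borane may add only slowly to the crowded trisubstituted alkene, boron may go to C3 (followed by β‑elimination of the ring oxygen), or the facial preference may be incomplete. The fallback sets out from chromene 18. Dihydroxylation with OsO4 (NMO, acetone–H2O) from the face opposite the C2 aryl group would give (2S,3R,4R)-5,7-bis(benzyloxy)-3-[4-(benzyloxy)-2,6-bis(methoxymethoxy)phenyl]-2-[3,4-bis(benzyloxy)phenyl]-3,4-dihydro-2H-chromene-3,4-diol F2. Dess–Martin oxidation of its secondary C4 hydroxyl would give (2S,3S)-5,7-bis(benzyloxy)-3-[4-(benzyloxy)-2,6-bis(methoxymethoxy)phenyl]-2-[3,4-bis(benzyloxy)phenyl]-3-hydroxy-2,3-dihydro-4H-chromen-4-one F3. SmI2 (THF–MeOH, −78 °C) would cleave the α C–OH bond reductively, and protonation of the samarium enolate from the face opposite the C2 aryl group would come back to the route at ketone 21.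

Step 6. The two sp2 substituents of the ketone may be discriminated poorly, giving low enantioselectivity, and some conjugate reduction may compete. The fallback sets out from enone 9. Luche reduction (NaBH4, CeCl3·7H2O, MeOH, −20 °C) would give racemic 2-[4-(benzyloxy)-2,6-bis(methoxymethoxy)phenyl]-1-[3,4-bis(benzyloxy)phenyl]prop-2-en-1-ol F4. Sharpless kinetic resolution (Ti(Oi-Pr)4, D-(−)-diisopropyl tartrate, t-BuOOH, 4 Å molecular sieves, CH2Cl2, −20 °C) would epoxidise the (R)‑enantiomer to the erythro epoxy alcohol (R)-[3,4-bis(benzyloxy)phenyl]{(2S)-2-[4-(benzyloxy)-2,6-bis(methoxymethoxy)phenyl]oxiran-2-yl}methanol F5. The unreacted (S)‑alcohol is separated, and the route is rejoined at 11.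

**Further compounds**
F1 | step 11 | 2,4-bis(benzyloxy)-6-{(1S)-2-[4-(benzyloxy)-2,6-bis(methoxymethoxy)phenyl]-1-[3,4-bis(benzyloxy)phenyl]-2-oxoethoxy}benzaldehyde | O=Cc1c(OCc2ccccc2)cc(OCc2ccccc2)cc1O[C@@H](c1ccc(OCc2ccccc2)c(OCc2ccccc2)c1)C(=O)c1c(OCOC)cc(OCc2ccccc2)cc1OCOC
F2 | step 12 | (2S,3R,4R)-5,7-bis(benzyloxy)-3-[4-(benzyloxy)-2,6-bis(methoxymethoxy)phenyl]-2-[3,4-bis(benzyloxy)phenyl]-3,4-dihydro-2H-chromene-3,4-diol | COCOc1cc(OCc2ccccc2)cc(OCOC)c1[C@@]1(O)[C@H](O)c2c(OCc3ccccc3)cc(OCc3ccccc3)cc2O[C@H]1c1ccc(OCc2ccccc2)c(OCc2ccccc2)c1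
F3 | step 12 | (2S,3S)-5,7-bis(benzyloxy)-3-[4-(benzyloxy)-2,6-bis(methoxymethoxy)phenyl]-2-[3,4-bis(benzyloxy)phenyl]-3-hydroxy-2,3-dihydro-4H-chromen-4-one | COCOc1cc(OCc2ccccc2)cc(OCOC)c1[C@@]1(O)C(=O)c2c(OCc3ccccc3)cc(OCc3ccccc3)cc2O[C@H]1c1ccc(OCc2ccccc2)c(OCc2ccccc2)c1
F4 | step 6 | racemic 2-[4-(benzyloxy)-2,6-bis(methoxymethoxy)phenyl]-1-[3,4-bis(benzyloxy)phenyl]prop-2-en-1-ol | OC(c1ccc(OCc2ccccc2)c(OCc2ccccc2)c1)C(=C)c1c(OCOC)cc(OCc2ccccc2)cc1OCOC
F5 | step 6 | (R)-[3,4-bis(benzyloxy)phenyl]{(2S)-2-[4-(benzyloxy)-2,6-bis(methoxymethoxy)phenyl]oxiran-2-yl}methanol | O[C@H](c1ccc(OCc2ccccc2)c(OCc2ccccc2)c1)[C@]1(c2c(OCOC)cc(OCc3ccccc3)cc2OCOC)CO1
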